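The whole plan hangs on opening the inner dihydrofuran at its C2–C3 and C2–O bonds. C3, the methine shared by that furan and the seven-membered ring, sits on ring A (the central benzene ring) next to the carbon bearing the furan oxygen; as a phenol, that oxygen can expel a leaving group from C3 and make it the exocyclic carbon of an ortho-quinone methide built into the cycloheptadiene ring. C2, with its aryl group, then comes in as the carbanion carbon of a benzylic sulfonium ylide. One [4+1] step closes the furan and sets C2 and C3 against the existing C10 centre. The precursor is an enantiopure bromo ortho-hydroxy dibenzosuberol.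

Key step: step 13

Remark (labels): ring A is the central benzene ring; C2 and C3 are the O–CH(aryl) carbon and the ring-fusion methine of the inner dihydrofuran; C10 is the CH(4-methoxyphenyl) carbon of the seven-membered ring; C2' and C3' are the corresponding carbons of the outer dihydrofuran.
Remark (chemistry): both sulfonium salts are made and used as tetrafluoroborates, because a halide counter-ion can re-open the labile 4-methoxybenzyl–sulfur bond; the carbinol carbons of 18 and 30 are epimer mixtures, which is immaterial because both epimers give the same ortho-quinone methide.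

Step 1
Reactants: 1 3,5-dimethoxybenzyl alcohol
Product: 2 2-bromo-3,5-dimethoxybenzyl alcohol
Conditions: NBS (1.05 equiv), MeCN, 0 °C to rt
Reagents that add atoms: N-bromosuccinimide, O=C1CCC(=O)N1Br
Why: Electrophilic aromatic bromination should go to the position next to the CH2OH group, which has one ortho and one para methoxy group and is less crowded than the site between the two methoxy groups.

Step 2
Reactants: 2 2-bromo-3,5-dimethoxybenzyl alcohol
Product: 3 2-bromo-1-(bromomethyl)-3,5-dimethoxybenzene
Conditions: PBr3 (0.4 equiv), CH2Cl2, 0 °C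
Reagents that add atoms: phosphorus tribromide, BrP(Br)Br
Why: Substitution of a primary benzylic alcohol by bromide through its phosphite ester, with the aryl bromide untouched.

Step 3
Reactants: 3 2-bromo-1-(bromomethyl)-3,5-dimethoxybenzene; 4 4-methoxybenzoyl chloride
Product: 6 2-(2-bromo-3,5-dimethoxyphenyl)-1-(4-methoxyphenyl)ethanone, via benzylzinc bromide 5 (not isolated)
Conditions: Zn dust, LiCl, THF, rt; then 4, Pd(PPh3)4 (2 mol %), THF, 0 °C to rt
Reagents that add atoms: none
Why: Zinc inserts into the benzylic C–Br bond only, and the benzylzinc is acylated by the acid chloride under palladium catalysis (Negishi-type acylation), which stops at the ketone.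

Step 4
Reactants: 6 2-(2-bromo-3,5-dimethoxyphenyl)-1-(4-methoxyphenyl)ethanone
Product: 8 (Z)-2-(2-bromo-3,5-dimethoxyphenyl)-1-(4-methoxyphenyl)ethenyl trifluoromethanesulfonate, via potassium (Z)-enolate 7 (not isolated)
Conditions: KN(SiMe3)2, THF, −78 °C; then PhNTf2, −78 to 0 °C
Reagents that add atoms: N-phenylbis(trifluoromethanesulfonimide), O=S(=O)(N(c1ccccc1)S(=O)(=O)C(F)(F)F)C(F)(F)F
Why: Enol triflate formation; deprotonation should give the enolate with oxygen cis to the bromoaryl group (the two aryl rings avoid allylic strain), and O-sulfonylation keeps that geometry.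

Step 5
Reactants: 9 methyl 3,5-dimethoxybenzoate
Product: 10 methyl 2-iodo-3,5-dimethoxybenzoate
Conditions: NIS, CF3CO2H (cat.), MeCN, rt
Reagents that add atoms: N-iodosuccinimide, O=C1CCC(=O)N1I
Why: Electrophilic aromatic iodination at C2, which is ortho and para to the two methoxy groups and less hindered than C4 between them.

Step 6
Reactants: 10 methyl 2-iodo-3,5-dimethoxybenzoate; 8 (Z)-2-(2-bromo-3,5-dimethoxyphenyl)-1-(4-methoxyphenyl)ethenyl trifluoromethanesulfonate
Product: 13 methyl 2-[(Z)-2-(2-bromo-3,5-dimethoxyphenyl)-1-(4-methoxyphenyl)ethenyl]-3,5-dimethoxybenzoate, via arylmagnesium chloride 11 (not isolated), via arylzinc chloride 12 (not isolated)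
Conditions: iPrMgCl·LiCl, THF, −40 °C; ZnCl2, −40 to 0 °C; then 8, Pd(PPh3)4 (5 mol %), THF, 50 °C
Reagents that add atoms: none
Why: Iodine–magnesium exchange (the ortho ester survives at −40 °C), transmetalation to zinc and Negishi coupling, which replaces the triflate with retention of alkene geometry and is expected to leave the di-ortho-substituted, electron-rich aryl bromide alone because its oxidative addition is much slower.

Step 7
Reactants: 13 methyl 2-[(Z)-2-(2-bromo-3,5-dimethoxyphenyl)-1-(4-methoxyphenyl)ethenyl]-3,5-dimethoxybenzoate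
Product: 14 methyl 2-[(1S)-2-(2-bromo-3,5-dimethoxyphenyl)-1-(4-methoxyphenyl)ethyl]-3,5-dimethoxybenzoate
Conditions: H2 (50 bar), [Ir(cod)((R)-tBu-PHOX)]BArF (2 mol %; cod = 1,5-cyclooctadiene, BArF = tetrakis[3,5-bis(trifluoromethyl)phenyl]borate), CH2Cl2, rt
Reagents that add atoms: none
Why: Iridium-catalysed asymmetric hydrogenation of a geometrically pure trisubstituted 1,1-diarylalkene, in which the chiral P,N ligand selects the alkene face and so sets the diarylmethine centre (S, later C10); the (R) ligand is assigned by analogy with (E)-1,2-diarylpropenes and its antipode would be used if the sense proved opposite.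

Step 8
Reactants: 14 methyl 2-[(1S)-2-(2-bromo-3,5-dimethoxyphenyl)-1-(4-methoxyphenyl)ethyl]-3,5-dimethoxybenzoate
Product: 15 2-[(1S)-2-(2-bromo-3,5-dimethoxyphenyl)-1-(4-methoxyphenyl)ethyl]-3,5-dimethoxybenzoic acid
Conditions: LiOH, THF/MeOH/H2O, 60 °C; then 1 M HCl
Reagents that add atoms: lithium hydroxide, [Li+].[OH-]
Why: Ester saponification by acyl–oxygen cleavage; the diarylmethine C–H is far too weakly acidic to epimerise.

Step 9
Reactants: 15 2-[(1S)-2-(2-bromo-3,5-dimethoxyphenyl)-1-(4-methoxyphenyl)ethyl]-3,5-dimethoxybenzoic acid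
Product: 16 (10S)-1-bromo-2,4,7,9-tetramethoxy-10-(4-methoxyphenyl)-10,11-dihydro-5H-dibenzo[a,d][7]annulen-5-one
Conditions: (CF3CO)2O, TfOH (cat.), CH2Cl2, 0 °C to rt
Reagents that add atoms: none
Why: Intramolecular Friedel–Crafts acylation through the mixed anhydride closes the seven-membered ring at the only free position ortho to the CH2 group (ortho and para to methoxy groups, the other ortho site being blocked by bromine), whereas six-ring closure onto the anisyl ring would need attack meta to its methoxy group.

Step 10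
Reactants: 16 (10S)-1-bromo-2,4,7,9-tetramethoxy-10-(4-methoxyphenyl)-10,11-dihydro-5H-dibenzo[a,d][7]annulen-5-one
Product: 17 (10S)-1-bromo-4-hydroxy-2,7,9-trimethoxy-10-(4-methoxyphenyl)-10,11-dihydro-5H-dibenzo[a,d][7]annulen-5-one
Conditions: BCl3 (1.5 equiv), CH2Cl2, −78 to 0 °C; aqueous work-up
Reagents that add atoms: none
Why: Chelation-controlled ether cleavage, in which boron bound to the ketone oxygen reaches only the one methoxy group ortho to the carbonyl.

Step 11
Reactants: 17 (10S)-1-bromo-4-hydroxy-2,7,9-trimethoxy-10-(4-methoxyphenyl)-10,11-dihydro-5H-dibenzo[a,d][7]annulen-5-one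
Product: 18 (10S)-1-bromo-2,7,9-trimethoxy-10-(4-methoxyphenyl)-10,11-dihydro-5H-dibenzo[a,d][7]annulene-4,5-diol
Conditions: NaBH4 (excess), THF/MeOH, 0 °C to rt
Reagents that add atoms: none
Why: Borohydride reduction of the diaryl ketone to the ortho-hydroxy benzhydrol; the new carbinol centre need not be controlled because it becomes planar in the next step.

Step 12
Reactants: 19 4-methoxybenzyl chloride; 20 tetrahydrothiophene
Product: 21 1-(4-methoxybenzyl)tetrahydrothiophenium tetrafluoroborate
Conditions: NaBF4, acetone, rt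
Reagents that add atoms: sodium tetrafluoroborate, [Na+].F[B-](F)(F)F
Why: S-Alkylation of the sulfide by the reactive benzylic chloride, driven to the non-nucleophilic salt by precipitation of NaCl (anion metathesis).

Step 13
Reactants: 18 (10S)-1-bromo-2,7,9-trimethoxy-10-(4-methoxyphenyl)-10,11-dihydro-5H-dibenzo[a,d][7]annulene-4,5-diol; 21 1-(4-methoxybenzyl)tetrahydrothiophenium tetrafluoroborate
Product: 25 (2S,3S,10S)-bromo pentamethyl ether of the ampelopsin B-type core, via tolyl sulfone 22 (not isolated), via ring-embedded ortho-quinone methide 23 (not isolated), via sulfonium ylide 24 (not isolated)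
Conditions: 4-MeC6H4SO2H (1.2 equiv), 4 Å molecular sieves, CH2Cl2, rt; then 21 (1.5 equiv), Cs2CO3 (4 equiv), 0 °C to rt
Reagents that add atoms: none
Why: The sulfinic acid first exchanges the doubly benzylic hydroxyl of 18 for a sulfinate leaving group, so that Cs2CO3 can generate ortho-quinone methide 23 from the phenoxide at room temperature (no heating of the semi-stabilised ylide) while it also deprotonates 21 to ylide 24; the ylide carbon adds to the methide carbon C3, ring A re-aromatises, and the phenoxide displaces tetrahydrothiophene. The closest known reaction is the formal [4+1] annulation of ortho-quinone methides, released by base from 2-(sulfonylalkyl)phenols, with sulfonium ylides to give trans-2,3-disubstituted 2,3-dihydrobenzofurans. The furan closes by 5-exo-tet substitution with inversion at C2. C3 is set by C10: strain against the flanking methoxy group should hold the C10 aryl group pseudo-axial over one face of the boat-shaped seven-membered ring, so the ylide should add to the opposite face, and C2 is set relative to C3 by the anti betaine, which leads to the trans ring. The step needs facial selectivity at C3 and reaction at carbon only; the rigid methide has a single electrophilic site and no alpha hydrogen through which it could tautomerise.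

Step 14
Reactants: 25 (2S,3S,10S)-bromo pentamethyl ether of the ampelopsin B-type core; 26 3,5-dimethoxybenzoyl chloride
Product: 28 (2S,3S,10S)-3,5-dimethoxyphenyl ketone on ring A, via aryllithium 27 (not isolated)
Conditions: n-BuLi (1.05 equiv), THF, −78 °C; then added to 26 (2 equiv), THF, −78 to 0 °C
Reagents that add atoms: none
Why: Bromine–lithium exchange followed by acylation of the aryllithium; the ketone formed is flanked by a di-ortho-substituted ring and should resist a second addition of the hindered aryllithium.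

Step 15
Reactants: 28 (2S,3S,10S)-3,5-dimethoxyphenyl ketone on ring A
Product: 29 (2S,3S,10S)-ortho-hydroxy 3,5-dimethoxyphenyl ketone
Conditions: BCl3 (1.2 equiv), CH2Cl2, −78 to −20 °C; aqueous work-up
Reagents that add atoms: none
Why: Chelation-controlled demethylation again picks the only methoxy group ortho to the ketone (the one on ring A), and the low temperature and near-stoichiometric BCl3 are meant to spare the benzylic furan ether.

Step 16
Reactants: 29 (2S,3S,10S)-ortho-hydroxy 3,5-dimethoxyphenyl ketone
Product: 30 (2S,3S,10S)-ortho-hydroxy benzhydrol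
Conditions: NaBH4 (excess), THF/MeOH, 0 °C to rt
Reagents that add atoms: none
Why: Borohydride reduction of the diaryl ketone; the carbinol configuration is again irrelevant.

Step 17
Reactants: 31 (2S,5S)-hexane-2,5-diol
Product: 32 (2S,5S)-hexane-2,5-diyl dimethanesulfonate
Conditions: MsCl, Et3N, CH2Cl2, 0 °C
Reagents that add atoms: methanesulfonyl chloride, CS(=O)(=O)Cl
Why: O-Sulfonylation, which forms O–S bonds only and leaves both carbon centres unchanged.

Step 18
Reactants: 32 (2S,5S)-hexane-2,5-diyl dimethanesulfonate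
Product: 33 (2R,5R)-2,5-dimethylthiolane
Conditions: Na2S·9H2O, DMSO, rt to 50 °C
Reagents that add atoms: sodium sulfide, [Na+].[Na+].[S-2]
Why: Double SN2 displacement by sulfide (the second one a 5-exo-tet ring closure) inverts both centres and gives the C2-symmetric (2R,5R) sulfide.

Step 19
Reactants: 19 4-methoxybenzyl chloride; 33 (2R,5R)-2,5-dimethylthiolane
Product: 34 (2R,5R)-1-(4-methoxybenzyl)-2,5-dimethylthiolan-1-ium tetrafluoroborate
Conditions: NaBF4, acetone, rt
Reagents that add atoms: sodium tetrafluoroborate, [Na+].F[B-](F)(F)F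
Why: S-Alkylation with anion metathesis as in step 12; because the sulfide is C2-symmetric, sulfur is not a stereocentre and a single salt forms.

Step 20
Reactants: 30 (2S,3S,10S)-ortho-hydroxy benzhydrol; 34 (2R,5R)-1-(4-methoxybenzyl)-2,5-dimethylthiolan-1-ium tetrafluoroborate
Product: 38 (2S,3S,10S,2'R,3'R)-heptamethyl ether of the target, via tolyl sulfone 35 (not isolated), via exocyclic ortho-quinone methide 36 (not isolated), via chiral sulfonium ylide 37 (not isolated)
Conditions: 4-MeC6H4SO2H (1.2 equiv), 4 Å molecular sieves, CH2Cl2, rt; then 34 (1.5 equiv), Cs2CO3 (4 equiv), 0 °C to rt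
Reagents that add atoms: none
Why: The same sulfinate-triggered [4+1] annulation of an ortho-quinone methide with a sulfonium ylide, now under reagent control: the C2-symmetric sulfide fixes which face of ylide 37 bonds to the methide carbon (sense assigned by analogy with its benzylidene transfer to aldehydes, which corresponds to 2'R here; the (2S,5S) sulfide would be used if the sense proved opposite), the anti betaine gives the trans ring (3'R), and 5-exo-tet closure with inversion at C2' completes the outer furan.

Step 21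
Reactants: 38 (2S,3S,10S,2'R,3'R)-heptamethyl ether of the target
Product: 39 CNP0136963.1
Conditions: BBr3 (12 equiv), CH2Cl2, −78 °C to rt; MeOH quench
Reagents that add atoms: none
Why: Lewis-acid cleavage of all seven aryl methyl ethers; both dihydrofurans are already the trans isomers, so any reversible ionisation at C2 or C2' should return the same configuration.

Compound list
1 | 3,5-dimethoxybenzyl alcohol | COc1cc(CO)cc(OC)c1 | starting material
2 | 2-bromo-3,5-dimethoxybenzyl alcohol | COc1cc(CO)c(Br)c(OC)c1 | intermediate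
3 | 2-bromo-1-(bromomethyl)-3,5-dimethoxybenzene | COc1cc(CBr)c(Br)c(OC)c1 | intermediate
4 | 4-methoxybenzoyl chloride | COc1ccc(C(=O)Cl)cc1 | starting material
5 | (2-bromo-3,5-dimethoxybenzyl)zinc bromide | COc1cc(C[Zn]Br)c(Br)c(OC)c1 | intermediate
6 | 2-(2-bromo-3,5-dimethoxyphenyl)-1-(4-methoxyphenyl)ethanone | COc1ccc(C(=O)Cc2cc(OC)cc(OC)c2Br)cc1 | intermediate
7 | potassium (Z)-enolate of 6 (oxygen cis to the bromoaryl group) | COc1ccc(/C([O-])=C/c2cc(OC)cc(OC)c2Br)cc1.[K+] | intermediate
8 | (Z)-2-(2-bromo-3,5-dimethoxyphenyl)-1-(4-methoxyphenyl)ethenyl trifluoromethanesulfonate | COc1ccc(/C(OS(=O)(=O)C(F)(F)F)=C/c2cc(OC)cc(OC)c2Br)cc1 | intermediate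
9 | methyl 3,5-dimethoxybenzoate | COC(=O)c1cc(OC)cc(OC)c1 | starting material
10 | methyl 2-iodo-3,5-dimethoxybenzoate | COC(=O)c1cc(OC)cc(OC)c1I | intermediate
11 | [2-(methoxycarbonyl)-4,6-dimethoxyphenyl]magnesium chloride | COC(=O)c1cc(OC)cc(OC)c1[Mg]Cl | intermediate
12 | [2-(methoxycarbonyl)-4,6-dimethoxyphenyl]zinc chloride | COC(=O)c1cc(OC)cc(OC)c1[Zn]Cl | intermediate
13 | methyl 2-[(Z)-2-(2-bromo-3,5-dimethoxyphenyl)-1-(4-methoxyphenyl)ethenyl]-3,5-dimethoxybenzoate (ester-bearing ring cis to the bromoaryl ring) | COC(=O)c1cc(OC)cc(OC)c1/C(c1ccc(OC)cc1)=C\c1cc(OC)cc(OC)c1Br | intermediate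
14 | methyl 2-[(1S)-2-(2-bromo-3,5-dimethoxyphenyl)-1-(4-methoxyphenyl)ethyl]-3,5-dimethoxybenzoate | COc1ccc([C@H](Cc2cc(OC)cc(OC)c2Br)c2c(OC)cc(OC)cc2C(=O)OC)cc1 | intermediate
15 | 2-[(1S)-2-(2-bromo-3,5-dimethoxyphenyl)-1-(4-methoxyphenyl)ethyl]-3,5-dimethoxybenzoic acid | COc1ccc([C@H](Cc2cc(OC)cc(OC)c2Br)c2c(OC)cc(OC)cc2C(=O)O)cc1 | intermediate
16 | (10S)-1-bromo-2,4,7,9-tetramethoxy-10-(4-methoxyphenyl)-10,11-dihydro-5H-dibenzo[a,d][7]annulen-5-one | COc1ccc([C@@H]2Cc3c(Br)c(OC)cc(OC)c3C(=O)c3cc(OC)cc(OC)c32)cc1 | intermediate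
17 | (10S)-1-bromo-4-hydroxy-2,7,9-trimethoxy-10-(4-methoxyphenyl)-10,11-dihydro-5H-dibenzo[a,d][7]annulen-5-one | COc1ccc([C@@H]2Cc3c(Br)c(OC)cc(O)c3C(=O)c3cc(OC)cc(OC)c32)cc1 | intermediate
18 | (10S)-1-bromo-2,7,9-trimethoxy-10-(4-methoxyphenyl)-10,11-dihydro-5H-dibenzo[a,d][7]annulene-4,5-diol (C5 epimers) | COc1ccc([C@@H]2Cc3c(Br)c(OC)cc(O)c3C(O)c3cc(OC)cc(OC)c32)cc1 | intermediate
19 | 4-methoxybenzyl chloride | COc1ccc(CCl)cc1 | starting material
20 | tetrahydrothiophene | C1CCSC1 | starting material
21 | 1-(4-methoxybenzyl)tetrahydrothiophenium tetrafluoroborate | COc1ccc(C[S+]2CCCC2)cc1.F[B-](F)(F)F | intermediate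
22 | (10S)-1-bromo-2,7,9-trimethoxy-10-(4-methoxyphenyl)-5-(4-methylphenylsulfonyl)-10,11-dihydro-5H-dibenzo[a,d][7]annulen-4-ol (C5 epimers) | COc1ccc([C@@H]2Cc3c(Br)c(OC)cc(O)c3C(S(=O)(=O)c3ccc(C)cc3)c3cc(OC)cc(OC)c32)cc1 | intermediate
23 | (10S)-1-bromo-2,7,9-trimethoxy-10-(4-methoxyphenyl)-10,11-dihydro-4H-dibenzo[a,d][7]annulen-4-one (ortho-quinone methide, C4a=C5 double bond inside the seven-membered ring) | COc1ccc([C@@H]2CC3=C(Br)C(OC)=CC(=O)C3=Cc3cc(OC)cc(OC)c32)cc1 | intermediate
24 | 4-methoxybenzylidene ylide of tetrahydrothiophene | COc1ccc([CH-][S+]2CCCC2)cc1 | intermediate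
25 | (2S,3S,10S)-bromo pentamethyl ether of the ampelopsin B-type core: trans-2-(4-methoxyphenyl)-2,3-dihydrofuran fused to ring A and, at C3, to the seven-membered ring; ring A also carries OMe and, next to the ring CH2, Br; C10 carries 4-methoxyphenyl; the second benzo ring carries two OMe | COc1ccc([C@@H]2Cc3c4c(cc(OC)c3Br)O[C@H](c3ccc(OC)cc3)[C@H]4c3cc(OC)cc(OC)c32)cc1 | intermediate
26 | 3,5-dimethoxybenzoyl chloride | COc1cc(cc(OC)c1)C(Cl)=O | starting material
27 | aryllithium from 25 (Li in place of Br) | COc1ccc([C@@H]2Cc3c4c(cc(OC)c3[Li])O[C@H](c3ccc(OC)cc3)[C@H]4c3cc(OC)cc(OC)c32)cc1 | intermediate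
28 | (2S,3S,10S)-ketone: 3,5-dimethoxybenzoyl group in place of Br on ring A of 25 | COc1ccc([C@@H]2Cc3c4c(cc(OC)c3C(=O)c3cc(OC)cc(OC)c3)O[C@H](c3ccc(OC)cc3)[C@H]4c3cc(OC)cc(OC)c32)cc1 | intermediate
29 | (2S,3S,10S)-ortho-hydroxy ketone: 28 with the ring A methoxy group next to the ketone as free OH | COc1ccc([C@@H]2Cc3c4c(cc(O)c3C(=O)c3cc(OC)cc(OC)c3)O[C@H](c3ccc(OC)cc3)[C@H]4c3cc(OC)cc(OC)c32)cc1 | intermediate
30 | (2S,3S,10S)-ortho-hydroxy benzhydrol from 29 (carbinol epimers) | COc1ccc([C@@H]2Cc3c4c(cc(O)c3C(O)c3cc(OC)cc(OC)c3)O[C@H](c3ccc(OC)cc3)[C@H]4c3cc(OC)cc(OC)c32)cc1 | intermediate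
31 | (2S,5S)-hexane-2,5-diol | C[C@H](O)CC[C@H](C)O | starting material
32 | (2S,5S)-hexane-2,5-diyl dimethanesulfonate | C[C@H](OS(C)(=O)=O)CC[C@H](C)OS(C)(=O)=O | intermediate
33 | (2R,5R)-2,5-dimethylthiolane | C[C@@H]1CC[C@@H](C)S1 | intermediate
34 | (2R,5R)-1-(4-methoxybenzyl)-2,5-dimethylthiolan-1-ium tetrafluoroborate | COc1ccc(C[S+]2[C@H](C)CC[C@H]2C)cc1.F[B-](F)(F)F | intermediate
35 | (2S,3S,10S)-p-tolyl sulfone from 30 (sulfonyl in place of the carbinol OH; epimers) | COc1ccc([C@@H]2Cc3c4c(cc(O)c3C(c3cc(OC)cc(OC)c3)S(=O)(=O)c3ccc(C)cc3)O[C@H](c3ccc(OC)cc3)[C@H]4c3cc(OC)cc(OC)c32)cc1 | intermediate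
36 | (2S,3S,10S)-ortho-quinone methide from 35 (ring A as dienone, exocyclic 3,5-dimethoxybenzylidene) | COc1ccc([C@@H]2CC3=C4C(=CC(=O)C3=Cc3cc(OC)cc(OC)c3)O[C@H](c3ccc(OC)cc3)[C@H]4c3cc(OC)cc(OC)c32)cc1 | intermediate
37 | 4-methoxybenzylidene ylide of (2R,5R)-2,5-dimethylthiolane | COc1ccc([CH-][S+]2[C@H](C)CC[C@H]2C)cc1 | intermediate
38 | (2S,3S,10S,2'R,3'R)-heptamethyl ether of the target | COc1ccc([C@@H]2Cc3c4c(cc5c3[C@@H](c3cc(OC)cc(OC)c3)[C@H](c3ccc(OC)cc3)O5)O[C@H](c3ccc(OC)cc3)[C@H]4c3cc(OC)cc(OC)c32)cc1 | intermediate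
39 | CNP0136963.1, (2S,3S,10S,2'R,3'R) | Oc1ccc([C@@H]2Cc3c4c(cc5c3[C@@H](c3cc(O)cc(O)c3)[C@H](c3ccc(O)cc3)O5)O[C@H](c3ccc(O)cc3)[C@H]4c3cc(O)cc(O)c32)cc1 | target

Total step count: 21. Longest linear sequence: 16 steps (1, 2, 3, 4, 6, 7, 8, 9, 10, 11, 13, 14, 15, 16, 20, 21).

Steps most likely to fail

Step 13. The ylide may add to both faces of the methide carbon, so that C3 forms as a mixture. The ortho-quinone methide may also return to its sulfinate or water adduct faster than the ylide captures it, and the sulfonium salt may benzylate the phenoxide on oxygen. The fallback sets out from 17 and comes back at 25, and brings in C2 as a nucleophile at the ketone instead of as an ylide at the methide. 4-Methoxybenzylmagnesium chloride (from 19 and Mg, 3 equiv, THF, 0 °C) should add to the ketone of 17 to give the tertiary benzylic alcohol F1. Catalytic TsOH in toluene at 60 °C should dehydrate it to the ortho-hydroxy stilbene F2, which carries an exocyclic 4-methoxybenzylidene group. The same acid should then protonate F2 at C3 and let the phenol capture the 4-methoxybenzylic cation at C2 (acid-mediated hydroalkoxylation of a 2-hydroxystilbene). Protonation and ring closure are reversible, so the trans ring and the C3 configuration would be set under thermodynamic control, and 25 would be separated from any C3 epimer by chromatography.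

Step 20. The facial preference imposed by the chiral sulfide may oppose that of the chiral core and give a mixture at C2' and C3', or addition to the crowded methide may be so slow that the ylide decays first. The fallback sets out from 29 and comes back at 38. 4-Methoxybenzylmagnesium chloride should add to the ketone of 29 to give the tertiary alcohol F3. Acid (catalytic TsOH, toluene, 60 °C) should dehydrate it to the ortho-hydroxy stilbene F4 and cyclise this to the trans outer dihydrofuran. In this variant the (2'R,3'R) and (2'S,3'S) trans isomers are expected side by side, and 38 would be isolated by chromatography, so separation replaces reagent control.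

Step 7. Hydrogenation of the crowded alkene may be slow, or face discrimination may be incomplete. The fallback sets out from 10 and 3 and comes back at 15, and replaces asymmetric catalysis by a racemic construction with classical resolution. The arylmagnesium 11 (made from 10 as in step 6) is added to 4-methoxybenzaldehyde, and the alkoxide should lactonise onto the ester to give 4,6-dimethoxy-3-(4-methoxyphenyl)phthalide F5. Deprotonation at C3 with KN(SiMe3)2 and alkylation with benzyl bromide 3 should give the 3-aryl-3-benzylphthalide F6. Ionic hydrogenation (Et3SiH, CF3CO2H, CH2Cl2) should cleave the tertiary, anisyl-activated lactone C–O bond reductively to the racemic acid F7. Crystallisation with 1-phenylethylamine (whichever enantiomer gives the less soluble salt of the S acid) should give the diastereomerically pure salt F8, from which 1 M HCl liberates 15.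

Further compounds
F1 | step 13 | tertiary alcohol from 17 and 4-methoxybenzylmagnesium chloride (C10 S; carbinol epimers) | COc1ccc([C@@H]2Cc3c(Br)c(OC)cc(O)c3C(O)(Cc3ccc(OC)cc3)c3cc(OC)cc(OC)c32)cc1
F2 | step 13 | ortho-hydroxy stilbene with exocyclic 4-methoxybenzylidene at C5 (C10 S; alkene isomers) | COc1ccc([C@@H]2Cc3c(Br)c(OC)cc(O)c3C(=Cc3ccc(OC)cc3)c3cc(OC)cc(OC)c32)cc1
F3 | step 20 | tertiary alcohol from 29 and 4-methoxybenzylmagnesium chloride (2S,3S,10S; carbinol epimers) | COc1ccc([C@@H]2Cc3c4c(cc(O)c3C(O)(Cc3ccc(OC)cc3)c3cc(OC)cc(OC)c3)O[C@H](c3ccc(OC)cc3)[C@H]4c3cc(OC)cc(OC)c32)cc1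
F4 | step 20 | ortho-hydroxy stilbene from F3 (2S,3S,10S; alkene isomers) | COc1ccc([C@@H]2Cc3c4c(cc(O)c3C(=Cc3ccc(OC)cc3)c3cc(OC)cc(OC)c3)O[C@H](c3ccc(OC)cc3)[C@H]4c3cc(OC)cc(OC)c32)cc1
F5 | step 7 | 4,6-dimethoxy-3-(4-methoxyphenyl)isobenzofuran-1(3H)-one (racemic) | COc1ccc(C2OC(=O)c3cc(OC)cc(OC)c32)cc1
F6 | step 7 | 3-(2-bromo-3,5-dimethoxybenzyl)-4,6-dimethoxy-3-(4-methoxyphenyl)isobenzofuran-1(3H)-one (racemic) | COc1ccc(C2(Cc3cc(OC)cc(OC)c3Br)OC(=O)c3cc(OC)cc(OC)c32)cc1
F7 | step 7 | racemic 2-[2-(2-bromo-3,5-dimethoxyphenyl)-1-(4-methoxyphenyl)ethyl]-3,5-dimethoxybenzoic acid | COc1ccc(C(Cc2cc(OC)cc(OC)c2Br)c2c(OC)cc(OC)cc2C(=O)O)cc1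
F8 | step 7 | 1-phenylethylammonium salt of the (S) acid 15 (hand of the amine not drawn) | COc1ccc([C@H](Cc2cc(OC)cc(OC)c2Br)c2c(OC)cc(OC)cc2C(=O)[O-])cc1.CC([NH3+])c1ccccc1
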